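At early times a flask tells you little about the question here, because the complex with two exchanged (B) is still building and the over-reaction product (P) sits near the scatter. So start from what is asked, and then read the later rows.

| setting | summer | dusk | spring | delta | alpha | theta | beta |
|---|---|---|---|---|---|---|---|
| starting complex | 0.14 M | 0.14 M | 0.14 M | 0.14 M (fed, over 15 h) | 0.14 M | 0.14 M | 0.14 M |
| incoming ligand | 0.252 M | 0.13 M | 0.19 M | 0.252 M | 0.252 M | 0.252 M (in portions, 4, over 15 h) | 0.252 M (fed, over 15 h) |
| remark | run made earlier | run made earlier | run made earlier | all else is in the flask from the start; the feed brings no volume worth counting | everything together at the start | first portion at the start, last at 15 h | all else is in the flask from the start; the feed brings no volume worth counting |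
| time |  |  |  | 20 h | 20 h | 20 h | 20 h |

| run | time / h | complex with two exchanged / % | over-reaction product / % |
|---|---|---|---|
| summer | 0.667 | 1.6 | 1.7 |
| summer | 2.00 | 8.4 | 2.0 |
| summer | 3.00 | 14.9 | 5.7 |
| summer | 5.00 | 15.7 | 14.0 |
| summer | 8.00 | 11.9 | 28.0 |
| summer | 10.0 | 11.9 | 34.6 |
| summer | 12.0 | 8.1 | 40.5 |
| dusk | 1.00 | 2.3 | 0.9 |
| dusk | 1.33 | 2.4 | 0 |
| dusk | 2.00 | 0.9 | 0 |
| dusk | 3.00 | 4.4 | 2.6 |
| dusk | 5.00 | 6.4 | 5.1 |
| dusk | 8.00 | 6.0 | 10.8 |
| dusk | 12.0 | 3.8 | 14.9 |
| spring | 1.00 | 2.4 | 0 |
| spring | 1.33 | 5.1 | 0.8 |
| spring | 2.00 | 7.2 | 0.5 |
| spring | 3.00 | 10.0 | 4.1 |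
| spring | 5.00 | 12.7 | 10.0 |
| spring | 8.00 | 9.7 | 19.4 |
| spring | 12.0 | 5.9 | 28.9 |

(each reading ± 1 percentage point)

* the best flask by share of complex with two exchanged in complex with two exchanged plus over-reaction product; "all alike" if 1.5 percentage points covers them all (delta / alpha / theta / beta / all alike)
* share of complex with two exchanged in complex with two exchanged plus over-reaction product at the end, delta
* share of complex with two exchanged in complex with two exchanged plus over-reaction product at the end, alpha
* share of complex with two exchanged in complex with two exchanged plus over-reaction product at the end, theta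
* share of complex with two exchanged in complex with two exchanged plus over-reaction product at the end, beta

- the numbers in the tables scatter with a standard deviation of 1 percentage point
- reactions considered so far: starting complex + incoming ligand -> leaving ligand + complex with one exchanged; complex with one exchanged + incoming ligand <-> leaving ligand + complex with two exchanged; complex with two exchanged -> over-reaction product; complex with one exchanged -> decomposed reagent

Take the summer table from 5.00 h on. From that row to 8.00 h, P gains per hour 0.338 h⁻¹ of the B standing. From 8.00 h to 12.0 h, the same reading is 0.312 h⁻¹. B has fallen, the rate has fallen with it, and their ratio holds within the scatter, so this loss is first order in B.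

Over the four rows B averages 11.9 %, while P gains 26 percentage points in 7.00 h. That gives a lifetime of B, τ, of 3.14 h. The dusk rows, with 0.13 M of ligand against 0.252 M, read 3.86 h.

Now suppose B is made at a steady rate through a run of length t, here 20 h, which is longer than τ. B then stands at rate times τ, and B plus P at rate times t. The share of B, the selectivity asked for, is therefore W = τ/t, the even-making share, which is 15.7 %. Making that leans late puts a flask above W, and making that leans early puts it below.

My own reckoning stops at a ranking. Alpha falls well under W and delta near it, while beta and theta, still receiving ligand up to 15 h, stand above it, too close for me to separate.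

The forecast gives 8 % for alpha, 10.5 % for delta, 19 % for theta and 21 % for beta, and picks beta. Calling B "C", its ground is that the share “depends on how fast C is still forming then”.

    starting complex + incoming ligand → leaving ligand + complex with one exchanged (k = 5.05 × 10⁻⁴ L mol⁻¹ s⁻¹)
    complex with one exchanged + incoming ligand ⇌ leaving ligand + complex with two exchanged (K = 2.40, k = 3.93 × 10⁻⁴ L mol⁻¹ s⁻¹)
    complex with two exchanged → over-reaction product (k = 8.09 × 10⁻⁵ s⁻¹)
    complex with one exchanged → decomposed reagent (k = 8.87 × 10⁻⁶ s⁻¹)

Theta comes out best at 21.1 %, against 19.4 % for beta, 14.3 % for delta and 6.18 % for alpha. Theta's lead over beta is 1.7 points, beyond the margin of 1.5 points, so the forecast's pick does not hold. At 20.0 h in theta, B is being made at 0.729 of the rate at which it is used. Against W, alpha stands at 0.394 and theta at 1.34.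

Now take the neighbour of theta charged with 0.63 M of incoming ligand. At 20.0 h this neighbour holds 3.31 % of complex with one exchanged and 0.0338 % of starting complex, less than the 82.0 % in B plus P, so its making leans early and W places it below 15.7 %. The flask gives 8.92 %.

(The data were computed for an exercise, and the scatter is random.)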